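**Retrosynthetic overview**

1. The ten-membered ring is closed last, by ring-closing metathesis across C1=C10 of an acyclic bis-epoxy dienone, giving the (Z)-enone.
2. Before that, one double Sharpless epoxidation of a skipped diene carrying two primary allylic alcohols sets C4, C5, C7 and C11; acetylation follows, and the C9 ketone is unveiled from a silyl-protected carbinol.
3. The skipped diene is joined at C6–C7 by Stille coupling of an east vinylstannane (C7–C14) with a west allylic bromide (C1–C6, C15).
4. East: 2-methylacetoacetate dianion + methacrolein → δ-lactone (its ring fixes the tetrasubstituted C7=C11 geometry) → enol triflate → reductive ring opening → stannane. West: propargyl alcohol → butynediol mono-silyl ether → hydroalumination/iodination → Negishi coupling (fixes the C4=C5 geometry).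
5. Order of ring formation: δ-lactone (temporary, opened again) → both oxiranes in one step → ten-membered carbocycle.

Assumption: locants are germacrane locants (ring C1–C10; C14 = CH3 on C10; C15 = CH2O on C4; C11 on C7 carries C12 = CH2O and C13 = CH3), so the target is (4R,5R,7S,11R,1(10)Z); the C9 carbinol of the intermediates is carried racemic (two C9 epimers after step 14) because step 16 oxidises it to the ketone.

TBS = tert-butyl(dimethyl)silyl; Tf = trifluoromethanesulfonyl.

**West fragment**

Step 1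
Reactants: 1 prop-2-yn-1-ol (propargyl alcohol)
Product: 2 tert-butyl(dimethyl)(prop-2-yn-1-yloxy)silane
Conditions: TBSCl, imidazole, CH2Cl2, 0 °C to rt
Reagents that add atoms: tert-butyldimethylsilyl chloride, CC(C)(C)[Si](C)(C)Cl
Why: O-Silylation masks the future C15 oxygen so that the later hydroalumination is directed only by the other, free hydroxyl.

Step 2
Reactants: 2 tert-butyl(dimethyl)(prop-2-yn-1-yloxy)silane; 3 paraformaldehyde
Product: 4 4-{[tert-butyl(dimethyl)silyl]oxy}but-2-yn-1-ol
Conditions: n-BuLi, THF, −78 °C; then 3, −78 °C to rt; H2O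
Reagents that add atoms: none
Why: Addition of the lithium acetylide to formaldehyde (acetylide hydroxymethylation) adds C6 as a free primary alcohol.

Step 3
Reactants: 4 4-{[tert-butyl(dimethyl)silyl]oxy}but-2-yn-1-ol
Product: 5 (2Z)-4-{[tert-butyl(dimethyl)silyl]oxy}-3-iodobut-2-en-1-ol
Conditions: NaAlH2(OCH2CH2OCH3)2, THF, 0 °C; then iodine, THF, −78 °C
Reagents that add atoms: iodine, [I][I]
Why: Hydroxyl-directed trans-hydroalumination and iodinolysis with retention put H on C5 and iodine on C4 cis to the free CH2OH, which fixes the geometry of the future C4=C5 alkene.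

Step 4
Reactants: 5 (2Z)-4-{[tert-butyl(dimethyl)silyl]oxy}-3-iodobut-2-en-1-ol; 6 but-3-en-1-ylzinc bromide
Product: 7 (2E)-3-({[tert-butyl(dimethyl)silyl]oxy}methyl)hepta-2,6-dien-1-ol
Conditions: Pd(dppf)Cl2 (5 mol %), THF, rt to 50 °C
Reagents that add atoms: none
Why: Negishi sp2–sp3 cross-coupling replaces iodine with retention, so the butenyl chain (C3–C1) is cis to C6 and the CH2OTBS group (C15) trans to it.

Step 5
Reactants: 7 (2E)-3-({[tert-butyl(dimethyl)silyl]oxy}methyl)hepta-2,6-dien-1-ol
Product: 8 {[(2E)-4-bromo-2-(but-3-en-1-yl)but-2-en-1-yl]oxy}(tert-butyl)dimethylsilane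
Conditions: CBr4, PPh3, CH2Cl2, 0 °C
Reagents that add atoms: tetrabromomethane, BrC(Br)(Br)Br
Why: The Appel reaction converts the primary allylic alcohol into the bromide without allylic transposition or loss of alkene geometry.

Step 6
Reactants: 8 {[(2E)-4-bromo-2-(but-3-en-1-yl)but-2-en-1-yl]oxy}(tert-butyl)dimethylsilane
Product: 9 (2E)-4-bromo-2-(but-3-en-1-yl)but-2-en-1-ol
Conditions: HF·pyridine, pyridine, THF, 0 °C (used at once)
Reagents that add atoms: none
Why: Fluoride desilylation frees the C15 hydroxyl that later directs the epoxidation, and the E geometry prevents the bromo alcohol from cyclising.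

**East fragment**

Step 7
Reactants: 10 ethyl 2-methyl-3-oxobutanoate; 11 2-methylprop-2-enal (methacrolein)
Product: 13 (±)-4-hydroxy-3-methyl-6-(prop-1-en-2-yl)-5,6-dihydro-2H-pyran-2-one, via δ-hydroxy-β-keto ester 12 (not isolated)
Conditions: NaH then n-BuLi, THF, 0 °C; 11, −78 °C; then 1 M NaOH (aq), rt; HCl (aq) to pH 2
Reagents that add atoms: none
Why: Weiler dianion aldol addition at the γ-carbon (1,2-addition to the enal) and lactonisation give the β-keto-δ-lactone whose ring will hold C12 and C8 cis on the future tetrasubstituted alkene; the C9 carbinol is racemic and is oxidised away later.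

Step 8
Reactants: 13 (±)-4-hydroxy-3-methyl-6-(prop-1-en-2-yl)-5,6-dihydro-2H-pyran-2-one
Product: 14 (±)-5-methyl-6-oxo-2-(prop-1-en-2-yl)-3,6-dihydro-2H-pyran-4-yl trifluoromethanesulfonate
Conditions: Tf2O, Et3N, CH2Cl2, −78 °C
Reagents that add atoms: trifluoromethanesulfonic anhydride, O=S(=O)(OS(=O)(=O)C(F)(F)F)C(F)(F)F
Why: Enol triflate formation on the cyclic enol gives a single alkene isomer because the C11=C7 bond is endocyclic.

Step 9
Reactants: 14 (±)-5-methyl-6-oxo-2-(prop-1-en-2-yl)-3,6-dihydro-2H-pyran-4-yl trifluoromethanesulfonate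
Product: 15 (±)-(2E)-1,5-dihydroxy-2,6-dimethylhepta-2,6-dien-3-yl trifluoromethanesulfonate
Conditions: i-Bu2AlH (4 equiv), CH2Cl2, −78 to 0 °C
Reagents that add atoms: none
Why: 1,2-Reduction of the unsaturated lactone by the aluminium hydride opens the ring to the diol and leaves the enol triflate intact, so the ring-enforced geometry (C12 cis to C8) passes into the acyclic series.

Step 10
Reactants: 15 (±)-(2E)-1,5-dihydroxy-2,6-dimethylhepta-2,6-dien-3-yl trifluoromethanesulfonate
Product: 16 (±)-(2E)-1,5-bis{[tert-butyl(dimethyl)silyl]oxy}-2,6-dimethylhepta-2,6-dien-3-yl trifluoromethanesulfonate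
Conditions: TBSOTf, 2,6-lutidine, CH2Cl2, −78 to 0 °C
Reagents that add atoms: tert-butyldimethylsilyl trifluoromethanesulfonate, CC(C)(C)[Si](C)(C)OS(=O)(=O)C(F)(F)F
Why: Silyl ether formation on both hydroxyls is the reliable way to get the hindered secondary C9 hydroxyl protected.

Step 11
Reactants: 16 (±)-(2E)-1,5-bis{[tert-butyl(dimethyl)silyl]oxy}-2,6-dimethylhepta-2,6-dien-3-yl trifluoromethanesulfonate
Product: 17 (±)-(2E)-5-{[tert-butyl(dimethyl)silyl]oxy}-1-hydroxy-2,6-dimethylhepta-2,6-dien-3-yl trifluoromethanesulfonate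
Conditions: HF·pyridine, pyridine, THF, 0 °C
Reagents that add atoms: none
Why: Selective desilylation cleaves the unhindered primary allylic silyl ether much faster than the hindered secondary one, leaving C12–OH free and the C9 allylic alcohol blocked from the later titanium-mediated epoxidation.

Step 12
Reactants: 17 (±)-(2E)-5-{[tert-butyl(dimethyl)silyl]oxy}-1-hydroxy-2,6-dimethylhepta-2,6-dien-3-yl trifluoromethanesulfonate
Product: 18 (±)-(2E)-5-{[tert-butyl(dimethyl)silyl]oxy}-2,6-dimethyl-3-(trimethylstannyl)hepta-2,6-dien-1-ol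
Conditions: (Me3Sn)2, Pd(PPh3)4 (5 mol %), LiCl, THF, 65 °C
Reagents that add atoms: hexamethylditin, C[Sn](C)(C)[Sn](C)(C)C
Why: Palladium-catalysed stannylation of the enol triflate replaces OTf by SnMe3 with retention and makes C7 the nucleophilic coupling site.

**Union and end game**

Step 13
Reactants: 18 (±)-(2E)-5-{[tert-butyl(dimethyl)silyl]oxy}-2,6-dimethyl-3-(trimethylstannyl)hepta-2,6-dien-1-ol; 9 (2E)-4-bromo-2-(but-3-en-1-yl)but-2-en-1-ol
Product: 19 (±)-(2E,5Z)-2-(but-3-en-1-yl)-5-(2-{[tert-butyl(dimethyl)silyl]oxy}-3-methylbut-3-en-1-yl)-6-methylhepta-2,5-diene-1,7-diol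
Conditions: Pd2(dba)3 (5 mol %), AsPh3 (20 mol %), CuI (10 mol %), NMP, 45 °C
Reagents that add atoms: none
Why: In this Stille alkenyl–allyl cross-coupling the π-allylpalladium species from the bromide is attacked at its unhindered CH2 terminus (C6), both alkene geometries are retained, and the neutral conditions tolerate the two free hydroxyls.

Step 14
Reactants: 19 skipped-diene diol
Product: 21 bis-epoxy diacetate (4R,5R,7S,11R; C9 epimers; full name in the list), via bis-epoxy diol 20 (not isolated)
Conditions: Ti(OiPr)4 (0.4 equiv), diisopropyl D-(−)-tartrate (0.5 equiv), t-BuOOH, 4 Å molecular sieves, CH2Cl2, −25 °C; then P(OMe)3; then Ac2O, Et3N, DMAP (cat.), −20 to 0 °C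
Reagents that add atoms: tert-butyl hydroperoxide, CC(C)(C)OO; acetic anhydride, CC(=O)OC(C)=O
Why: In this double Sharpless asymmetric epoxidation with in situ acetylation, the D-(−)-tartrate complex epoxidises each primary allylic alcohol on the face opposite to the one L-(+)-tartrate uses (geraniol → (2S,3S)), which gives 4R,5R and 7S,11R; the two undirected terminal alkenes do not react.

Step 15
Reactants: 21 bis-epoxy diacetate silyl ether
Product: 22 bis-epoxy diacetate C9 alcohol (C9 epimers)
Conditions: Bu4NF, AcOH, THF, rt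
Reagents that add atoms: none
Why: Fluoride desilylation buffered with acetic acid removes the secondary silyl ether without acetate cleavage, acetyl migration or oxirane opening.

Step 16
Reactants: 22 bis-epoxy diacetate C9 alcohol
Product: 23 bis-epoxy diacetate isopropenyl ketone (single stereoisomer)
Conditions: Dess–Martin periodinane, NaHCO3, CH2Cl2, 0 °C to rt
Reagents that add atoms: none
Why: Buffered Dess–Martin oxidation makes the C9 ketone under non-basic conditions that spare the β,γ-oxirane, the two C9 epimers converge to one compound, and minor epoxide diastereomers from step 14 are removed here by chromatography.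

Step 17
Reactants: 23 bis-epoxy diacetate isopropenyl ketone
Product: 24 CNP0185847.2, (4R,5R,7S,11R,1(10)Z)-12,15-diacetoxy-4,5:7,11-diepoxygermacr-1(10)-en-9-one
Conditions: second-generation Hoveyda–Grubbs catalyst RuCl2(H2IMes)(=CH-C6H4-2-O-i-Pr) (15 mol %), 1,4-benzoquinone (20 mol %), toluene (1 mM), 80 °C
Reagents that add atoms: none
Why: In this ring-closing metathesis at high dilution the catalyst loads on the terminal vinyl group and closes onto the methacryloyl alkene; the two oxiranes pre-fold the chain, and the ten-membered ring accommodates the conjugated trisubstituted alkene only with the ring carbons cis, which is the required Z geometry.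

**Compound list**

1 | prop-2-yn-1-ol | C#CCO | starting material
2 | tert-butyl(dimethyl)(prop-2-yn-1-yloxy)silane | C#CCO[Si](C)(C)C(C)(C)C | intermediate
3 | paraformaldehyde (monomer unit shown) | C=O | starting material
4 | 4-{[tert-butyl(dimethyl)silyl]oxy}but-2-yn-1-ol | OCC#CCO[Si](C)(C)C(C)(C)C | intermediate
5 | (2Z)-4-{[tert-butyl(dimethyl)silyl]oxy}-3-iodobut-2-en-1-ol | OC/C=C(\[I])CO[Si](C)(C)C(C)(C)C | intermediate
6 | but-3-en-1-ylzinc bromide (commercial THF solution) | C=CCC[Zn]Br | starting material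
7 | (2E)-3-({[tert-butyl(dimethyl)silyl]oxy}methyl)hepta-2,6-dien-1-ol | OC/C=C(\CCC=C)CO[Si](C)(C)C(C)(C)C | intermediate
8 | {[(2E)-4-bromo-2-(but-3-en-1-yl)but-2-en-1-yl]oxy}(tert-butyl)dimethylsilane | BrC/C=C(\CCC=C)CO[Si](C)(C)C(C)(C)C | intermediate
9 | (2E)-4-bromo-2-(but-3-en-1-yl)but-2-en-1-ol | BrC/C=C(\CCC=C)CO | intermediate
10 | ethyl 2-methyl-3-oxobutanoate | CCOC(=O)C(C)C(C)=O | starting material
11 | 2-methylprop-2-enal (methacrolein) | CC(=C)C=O | starting material
12 | ethyl 5-hydroxy-2,6-dimethyl-3-oxohept-6-enoate (racemic, both diastereomers) | CCOC(=O)C(C)C(=O)CC(O)C(C)=C | intermediate (not isolated)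
13 | (±)-4-hydroxy-3-methyl-6-(prop-1-en-2-yl)-5,6-dihydro-2H-pyran-2-one | CC1=C(O)CC(C(C)=C)OC1=O | intermediate
14 | (±)-5-methyl-6-oxo-2-(prop-1-en-2-yl)-3,6-dihydro-2H-pyran-4-yl trifluoromethanesulfonate | CC1=C(OS(=O)(=O)C(F)(F)F)CC(C(C)=C)OC1=O | intermediate
15 | (±)-(2E)-1,5-dihydroxy-2,6-dimethylhepta-2,6-dien-3-yl trifluoromethanesulfonate | OC/C(C)=C(\CC(O)C(C)=C)OS(=O)(=O)C(F)(F)F | intermediate
16 | (±)-(2E)-1,5-bis{[tert-butyl(dimethyl)silyl]oxy}-2,6-dimethylhepta-2,6-dien-3-yl trifluoromethanesulfonate | CC(C)(C)[Si](C)(C)OC/C(C)=C(\CC(O[Si](C)(C)C(C)(C)C)C(C)=C)OS(=O)(=O)C(F)(F)F | intermediate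
17 | (±)-(2E)-5-{[tert-butyl(dimethyl)silyl]oxy}-1-hydroxy-2,6-dimethylhepta-2,6-dien-3-yl trifluoromethanesulfonate | OC/C(C)=C(\CC(O[Si](C)(C)C(C)(C)C)C(C)=C)OS(=O)(=O)C(F)(F)F | intermediate
18 | (±)-(2E)-5-{[tert-butyl(dimethyl)silyl]oxy}-2,6-dimethyl-3-(trimethylstannyl)hepta-2,6-dien-1-ol | OC/C(C)=C(\CC(O[Si](C)(C)C(C)(C)C)C(C)=C)[Sn](C)(C)C | intermediate
19 | (±)-(2E,5Z)-2-(but-3-en-1-yl)-5-(2-{[tert-butyl(dimethyl)silyl]oxy}-3-methylbut-3-en-1-yl)-6-methylhepta-2,5-diene-1,7-diol | OC/C(CCC=C)=C/C/C(CC(O[Si](C)(C)C(C)(C)C)C(C)=C)=C(\C)CO | intermediate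
20 | [(2R,3R)-2-(but-3-en-1-yl)-3-{[(2S,3R)-2-(2-{[tert-butyl(dimethyl)silyl]oxy}-3-methylbut-3-en-1-yl)-3-(hydroxymethyl)-3-methyloxiran-2-yl]methyl}oxiran-2-yl]methanol (both epimers at the silyloxy carbon) | OC[C@@]1(CCC=C)O[C@@H]1C[C@@]2(CC(O[Si](C)(C)C(C)(C)C)C(C)=C)O[C@]2(C)CO | intermediate (not isolated)
21 | [(2R,3R)-3-{[(2S,3R)-3-(acetoxymethyl)-2-(2-{[tert-butyl(dimethyl)silyl]oxy}-3-methylbut-3-en-1-yl)-3-methyloxiran-2-yl]methyl}-2-(but-3-en-1-yl)oxiran-2-yl]methyl acetate (both epimers at the silyloxy carbon) | CC(=O)OC[C@@]1(CCC=C)O[C@@H]1C[C@@]2(CC(O[Si](C)(C)C(C)(C)C)C(C)=C)O[C@]2(C)COC(C)=O | intermediate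
22 | [(2R,3R)-3-{[(2R,3R)-3-(acetoxymethyl)-2-(2-hydroxy-3-methylbut-3-en-1-yl)-3-methyloxiran-2-yl]methyl}-2-(but-3-en-1-yl)oxiran-2-yl]methyl acetate (both carbinol epimers; same geometry as 21, the C7 descriptor changes only through the priority rules) | CC(=O)OC[C@@]1(CCC=C)O[C@@H]1C[C@@]2(CC(O)C(C)=C)O[C@]2(C)COC(C)=O | intermediate
23 | [(2R,3R)-3-{[(2S,3R)-3-(acetoxymethyl)-3-methyl-2-(3-methyl-2-oxobut-3-en-1-yl)oxiran-2-yl]methyl}-2-(but-3-en-1-yl)oxiran-2-yl]methyl acetate | CC(=O)OC[C@@]1(CCC=C)O[C@@H]1C[C@@]2(CC(=O)C(C)=C)O[C@]2(C)COC(C)=O | intermediate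
24 | CNP0185847.2, (4R,5R,7S,11R,1(10)Z)-12,15-diacetoxy-4,5:7,11-diepoxygermacr-1(10)-en-9-one | CC(=O)OC[C@]12CC/C=C(/C)C(=O)C[C@]3(C[C@H]1O2)O[C@]3(C)COC(C)=O | target

**Step count and risks**

Total step count: 17 (west 1–6, east 7–12, common 13–17).
Longest linear sequence: 11 steps (1–6 then 13–17; the east branch 7–12 then 13–17 is equally long).

Steps most likely to fail:

Step 17 (ring-closing metathesis to a strained ten-membered ring at an electron-poor 1,1-disubstituted alkene; oligomers or no turnover are possible). Fallback: close the ring before the ketone exists. Setting out from alcohol 22, ring-closing metathesis of the more reactive allylic alcohol (same catalyst, high dilution) gives the ten-membered (Z)-allylic alcohol F1 as its two C9 epimers, and Dess–Martin oxidation of F1 comes back to the route at 24.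

Step 13 (Stille coupling of a hindered tetrasubstituted vinylstannane; transmetalation may be too slow and the allyl bromide may homocouple). Fallback: change the nucleophile to boron. Setting out from triflate 17, Miyaura borylation (bis(pinacolato)diboron, Pd(dppf)Cl2, KOPh, dioxane, 80 °C) gives the pinacol boronate F2, and Suzuki–Miyaura allyl–alkenyl coupling of F2 with bromide 9 (Pd(PPh3)4, K3PO4, THF/H2O) comes back to the route at 19.

Step 14 (two epoxidations, one on a tetrasubstituted alkene, plus acetylation in one flask; incomplete conversion or titanium-mediated oxirane opening are possible). Fallback: epoxidise one allylic alcohol at a time. Setting out from stannane 18 and the silyl-protected bromide 8, Stille coupling gives the mono-alcohol F3. Sharpless epoxidation of its single tetrasubstituted allylic alcohol (stoichiometric Ti(OiPr)4 and diisopropyl D-(−)-tartrate) and acetylation give the epoxy acetate F4. Selective removal of the primary silyl group (HF·pyridine) gives the allylic alcohol F5, and a second Sharpless epoxidation with the same tartrate followed by acetylation comes back to the route at 21.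

**Further compounds**

F1 | step 17 | ten-membered (1(10)Z)-allylic alcohol, 24 with C9 as CH–OH (both C9 epimers) | CC(=O)OC[C@]12CC/C=C(/C)C(O)C[C@]3(C[C@H]1O2)O[C@]3(C)COC(C)=O
F2 | step 13 | (±)-(2Z)-5-{[tert-butyl(dimethyl)silyl]oxy}-2,6-dimethyl-3-(4,4,5,5-tetramethyl-1,3,2-dioxaborolan-2-yl)hepta-2,6-dien-1-ol | OC/C(C)=C(\CC(O[Si](C)(C)C(C)(C)C)C(C)=C)B1OC(C)(C)C(C)(C)O1
F3 | step 14 | (±)-19 with the C15 hydroxyl as its TBS ether (C12 hydroxyl free) | CC(C)(C)[Si](C)(C)OC/C(CCC=C)=C/C/C(CC(O[Si](C)(C)C(C)(C)C)C(C)=C)=C(\C)CO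
F4 | step 14 | (7S,11R)-7,11-epoxy-12-acetate of F3, C4=C5 alkene intact (both C9 epimers) | CC(C)(C)[Si](C)(C)OC/C(CCC=C)=C/C[C@@]1(CC(O[Si](C)(C)C(C)(C)C)C(C)=C)O[C@]1(C)COC(C)=O
F5 | step 14 | F4 with the C15 hydroxyl free (both C9 epimers) | OC/C(CCC=C)=C/C[C@@]1(CC(O[Si](C)(C)C(C)(C)C)C(C)=C)O[C@]1(C)COC(C)=O
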